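The route cuts ring A of the 6-hydroxychromone unit at two neighbouring carbons: C5, which carries the biaryl bond, and C4a, which carries the C4 carbonyl. Because these two carbons sit between the oxygen-bearing C6 and C8a, they correspond to the triple bond of symmetrical 3,6-dimethoxybenzyne. In a single operation a ring B aryl Grignard reagent (formyl group masked as a dioxolane) adds to this aryne and the neighbouring aryl-magnesium carbon is formylated with DMF, giving a biaryl 2,2'-dialdehyde after acidic work-up. The precursors are lithiated 2-fluoro-1,4-dimethoxybenzene and the Grignard reagent. Both 2-(2-phenylethyl)pyranone rings are then grown in parallel through ynones.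

Key step: step 4

Assumption: the SMILES fixes no configuration at the biaryl axis, so the target is made without atropisomer control (unit A = 6-hydroxychromone with benzene ring A, unit B = 8-hydroxychromone with benzene ring B).

Step 1
Reactants: 1 2,3-dimethoxybenzaldehyde
Product: 2 6-bromo-2,3-dimethoxybenzaldehyde
Conditions: NBS (1.1 equiv), DMF, rt, dark
Reagents that add atoms: N-bromosuccinimide, O=C1CCC(=O)N1Br
Why: Electrophilic aromatic bromination, which for this aldehyde with NBS in DMF is established to go to C6, the position para to the 3-methoxy group.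

Step 2
Reactants: 2 6-bromo-2,3-dimethoxybenzaldehyde
Product: 3 2-(6-bromo-2,3-dimethoxyphenyl)-1,3-dioxolane
Conditions: ethylene glycol (3 equiv), TsOH·H2O (cat.), toluene, reflux, Dean–Stark trap
Reagents that add atoms: ethylene glycol, OCCO
Why: Acid-catalysed acetalisation driven by azeotropic removal of water masks the formyl group against the organometallic reagents that follow.

Step 3
Reactants: 3 2-(6-bromo-2,3-dimethoxyphenyl)-1,3-dioxolane
Product: 4 [2-(1,3-dioxolan-2-yl)-3,4-dimethoxyphenyl]magnesium bromide (THF solution, titrated and used directly)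
Conditions: Mg turnings (activated with a crystal of I2), THF, 40–65 °C
Reagents that add atoms: magnesium, [Mg]
Why: Grignard formation by insertion of magnesium into the aryl C–Br bond, with the cyclic acetal inert to the reagent and able to stabilise it by chelation.

Step 4
Reactants: 5 2-fluoro-1,4-dimethoxybenzene; 4 [2-(1,3-dioxolan-2-yl)-3,4-dimethoxyphenyl]magnesium bromide
Product: 10 3,3',4',6-tetramethoxybiphenyl-2,2'-dicarbaldehyde, via 2-fluoro-3,6-dimethoxyphenyllithium 6 (not isolated), via 3,6-dimethoxybenzyne 7 (not isolated), via biaryl magnesium bromide 8 (not isolated), via dioxolane-protected biaryl monoaldehyde 9 (not isolated)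
Conditions: 5, n-BuLi (1.0 equiv), THF, −78 °C, 45 min; add 4 (1.5 equiv in THF), −78 °C → rt, 12 h; DMF (5 equiv), 0 °C → rt; 2 M aq HCl, THF, rt, 2 h
Reagents that add atoms: N,N-dimethylformamide, CN(C)C=O; water, O
Why: n-BuLi removes the proton of 5 lying between F and OMe (directed ortho-lithiation) to give 6, which on warming loses LiF to form the strained, symmetric aryne 7. The nucleophilic aryl carbon of 4 (future C5 of unit B) adds to one aryne carbon, forming the hindered biaryl bond and placing magnesium on the adjacent carbon (future C4a of unit A) in 8, which then attacks DMF to give a hemiaminal magnesium alkoxide; aqueous HCl liberates the formyl group (9) and cleaves the dioxolane in the same work-up to give 10. The closest known reaction type is aryne carbomagnesiation by an aryl Grignard reagent followed by electrophilic quench of the 2-biaryl magnesium species, combined with the standard Bouveault formylation of aryl Grignard reagents. No ring is closed and no stereocentre is formed; the biaryl axis arises without control. The only selectivity needed is positional: both aryne carbons are equivalent because each is flanked by a methoxy group, the attacking carbon of ring B is fixed by the bromine installed in step 1, and having 4 in excess before the mixture warms favours cross-addition over capture of 7 by 6.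

Step 5
Reactants: 10 3,3',4',6-tetramethoxybiphenyl-2,2'-dicarbaldehyde; 11 4-phenyl-1-butyne
Product: 13 1,1'-(3,3',4',6-tetramethoxybiphenyl-2,2'-diyl)bis(5-phenylpent-2-yn-1-ol) (mixture of diastereomers), via lithium 4-phenylbut-1-yn-1-ide 12 (not isolated)
Conditions: 11 (5 equiv), n-BuLi (4.8 equiv), THF, −78 °C, 30 min; add 10 in THF, −78 °C → 0 °C; H2O quench
Reagents that add atoms: none
Why: Twofold 1,2-addition of a lithium acetylide to the aryl aldehydes, in which the excess nucleophile should drain the reversible seven-membered lactolate formed after the first addition; the two carbinol centres form without control and are erased in step 6.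

Step 6
Reactants: 13 1,1'-(3,3',4',6-tetramethoxybiphenyl-2,2'-diyl)bis(5-phenylpent-2-yn-1-ol)
Product: 14 1,1'-(3,3',4',6-tetramethoxybiphenyl-2,2'-diyl)bis(5-phenylpent-2-yn-1-one)
Conditions: Dess–Martin periodinane (3 equiv), CH2Cl2, 0 °C → rt; aq Na2S2O3/NaHCO3 work-up
Reagents that add atoms: none
Why: Dess–Martin oxidation converts the benzylic propargylic secondary alcohols into conjugated ynones under near-neutral conditions that should leave the electron-rich rings and the alkynes untouched.

Step 7
Reactants: 14 1,1'-(3,3',4',6-tetramethoxybiphenyl-2,2'-diyl)bis(5-phenylpent-2-yn-1-one)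
Product: 15 1,1'-(3,3'-dihydroxy-4',6-dimethoxybiphenyl-2,2'-diyl)bis(5-phenylpent-2-yn-1-one)
Conditions: BCl3 (1 M in CH2Cl2, 3 equiv), CH2Cl2, −78 °C → 0 °C; ice-water quench
Reagents that add atoms: none
Why: Chelation-directed Lewis-acid demethylation, in which BCl3 bridges each ketone oxygen and its ortho methoxy oxygen in a six-membered chelate so that chloride removes only those two methyl groups while the two non-chelated methyl ethers should persist at or below 0 °C.

Step 8
Reactants: 15 1,1'-(3,3'-dihydroxy-4',6-dimethoxybiphenyl-2,2'-diyl)bis(5-phenylpent-2-yn-1-one)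
Product: 17 6-methoxy-5-[8-methoxy-4-oxo-2-(2-phenylethyl)-4H-chromen-5-yl]-2-(2-phenylethyl)-4H-chromen-4-one, via bis(diethylamino enone) 16 (not isolated)
Conditions: Et2NH (10 equiv), EtOH, rt → 60 °C; concentrate; 1 M aq HCl, THF, rt
Reagents that add atoms: none
Why: Aza-Michael addition of the secondary amine to each ynone gives a β-amino enone, onto whose β-carbon the ortho phenol closes in 6-endo-trig fashion with expulsion of the amine (addition–elimination), an established chromone synthesis that avoids the 5-exo aurone pathway.

Step 9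
Reactants: 17 6-methoxy-5-[8-methoxy-4-oxo-2-(2-phenylethyl)-4H-chromen-5-yl]-2-(2-phenylethyl)-4H-chromen-4-one
Product: 18 6-hydroxy-5-[8-hydroxy-4-oxo-2-(2-phenylethyl)-4H-chromen-5-yl]-2-(2-phenylethyl)-4H-chromen-4-one (CNP0392394.0)
Conditions: BBr3 (8 equiv), CH2Cl2, −78 °C → rt; ice-water quench
Reagents that add atoms: none
Why: BBr3 ether cleavage (Lewis-acid demethylation) should remove the two remaining aryl methyl ethers, and the chromone cores and phenylethyl chains are expected to tolerate it.

Compound list
1 | 2,3-dimethoxybenzaldehyde | COc1cccc(C=O)c1OC | starting material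
2 | 6-bromo-2,3-dimethoxybenzaldehyde | COc1ccc(Br)c(C=O)c1OC | intermediate
3 | 2-(6-bromo-2,3-dimethoxyphenyl)-1,3-dioxolane | COc1ccc(Br)c(C2OCCO2)c1OC | intermediate
4 | [2-(1,3-dioxolan-2-yl)-3,4-dimethoxyphenyl]magnesium bromide | COc1ccc([Mg]Br)c(C2OCCO2)c1OC | intermediate
5 | 2-fluoro-1,4-dimethoxybenzene | COc1ccc(OC)c(F)c1 | starting material
6 | (2-fluoro-3,6-dimethoxyphenyl)lithium | COc1ccc(OC)c([Li])c1F | intermediate
7 | 3,6-dimethoxybenzyne (1,4-dimethoxy-2,3-didehydrobenzene) | COC1=CC=C(OC)C#C1 | intermediate
8 | {2-[2-(1,3-dioxolan-2-yl)-3,4-dimethoxyphenyl]-3,6-dimethoxyphenyl}magnesium bromide | COc1ccc(OC)c([Mg]Br)c1-c1ccc(OC)c(OC)c1C1OCCO1 | intermediate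
9 | 2-[2-(1,3-dioxolan-2-yl)-3,4-dimethoxyphenyl]-3,6-dimethoxybenzaldehyde | COc1ccc(OC)c(C=O)c1-c1ccc(OC)c(OC)c1C1OCCO1 | intermediate
10 | 3,3',4',6-tetramethoxybiphenyl-2,2'-dicarbaldehyde | COc1ccc(OC)c(C=O)c1-c1ccc(OC)c(OC)c1C=O | intermediate
11 | 4-phenyl-1-butyne | C#CCCc1ccccc1 | starting material
12 | lithium 4-phenylbut-1-yn-1-ide | [Li]C#CCCc1ccccc1 | intermediate
13 | 1,1'-(3,3',4',6-tetramethoxybiphenyl-2,2'-diyl)bis(5-phenylpent-2-yn-1-ol), mixture of diastereomers (carbinol centres and axis uncontrolled) | COc1ccc(OC)c(C(O)C#CCCc2ccccc2)c1-c1ccc(OC)c(OC)c1C(O)C#CCCc1ccccc1 | intermediate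
14 | 1,1'-(3,3',4',6-tetramethoxybiphenyl-2,2'-diyl)bis(5-phenylpent-2-yn-1-one) | COc1ccc(OC)c(C(=O)C#CCCc2ccccc2)c1-c1ccc(OC)c(OC)c1C(=O)C#CCCc1ccccc1 | intermediate
15 | 1,1'-(3,3'-dihydroxy-4',6-dimethoxybiphenyl-2,2'-diyl)bis(5-phenylpent-2-yn-1-one) | COc1ccc(O)c(C(=O)C#CCCc2ccccc2)c1-c1ccc(OC)c(O)c1C(=O)C#CCCc1ccccc1 | intermediate
16 | (2E,2'E)-1,1'-(3,3'-dihydroxy-4',6-dimethoxybiphenyl-2,2'-diyl)bis[3-(diethylamino)-5-phenylpent-2-en-1-one] (E geometry expected, not needed for ring closure) | COc1ccc(O)c(C(=O)/C=C(\CCc2ccccc2)N(CC)CC)c1-c1ccc(OC)c(O)c1C(=O)/C=C(\CCc1ccccc1)N(CC)CC | intermediate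
17 | 6-methoxy-5-[8-methoxy-4-oxo-2-(2-phenylethyl)-4H-chromen-5-yl]-2-(2-phenylethyl)-4H-chromen-4-one | O=c1cc(CCc2ccccc2)oc2ccc(OC)c(-c3ccc(OC)c4oc(CCc5ccccc5)cc(=O)c34)c12 | intermediate
18 | 6-hydroxy-5-[8-hydroxy-4-oxo-2-(2-phenylethyl)-4H-chromen-5-yl]-2-(2-phenylethyl)-4H-chromen-4-one (biaryl axis unassigned) | O=c1cc(CCc2ccccc2)oc2ccc(O)c(-c3ccc(O)c4oc(CCc5ccccc5)cc(=O)c34)c12 | target

Total step count: 9.
Longest linear sequence: 9 steps (1 → 2 → 3 → 4 → 10 → 13 → 14 → 15 → 17 → 18); 5 and 11 enter as purchased materials.

Steps most likely to fail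

Step 4. The congested aryl-magnesium carbon of 8, flanked by a methoxy group and the new aryl ring, may be captured by DMF only slowly, so that protonation on work-up competes with formylation. A slow quench also gives the aryl-magnesium carbon time to attack the nearby acetal if the mixture is warmed. The fallback sets out from the in-flask magnesium species 8, generated exactly as in step 4, and separates bond formation from formylation. Compound 8 is quenched at 0 °C with I2 in THF, the electrophile with the closest precedent for this type of intermediate, to give 2-[6-(2-iodo-3,6-dimethoxyphenyl)-2,3-dimethoxyphenyl]-1,3-dioxolane F1, which is isolated. Iodine–lithium exchange with n-BuLi in THF at −78 °C then provides a far more reactive aryllithium, and addition of DMF should deliver the monoaldehyde 9, at which the fallback comes back to the route. Hydrolysis of 9 with aqueous HCl in THF as in the work-up of step 4 then gives 10.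

Step 7. Chemoselectivity may be lost because chloride or HCl can add across the BCl3-activated ynones, the freed phenols can close prematurely, or a non-chelated methyl ether can be cleaved. A β-chlorovinyl ketone formed in this way would still be converted by Et2NH in step 8 into the same enaminone, so part of this risk is self-correcting. The fallback sets out from 14 and replaces steps 7 and 8 by an iodocyclisation. With ICl (2.4 equiv) in CH2Cl2 at −78 °C each ortho methoxy oxygen attacks the iodonium-activated alkyne in 6-endo mode and chloride removes the methyl group, giving 3-iodo-5-[3-iodo-8-methoxy-4-oxo-2-(2-phenylethyl)-4H-chromen-5-yl]-6-methoxy-2-(2-phenylethyl)-4H-chromen-4-one F4. Hydrodeiodination with Pd(OAc)2 (cat.), PPh3 and HCO2Na in DMF at 80 °C then returns to the route at 17 and would also remove any iodine introduced on the aromatic rings.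

Step 5. The reaction may stall after the first addition because the new alkoxide closes onto the second formyl group as a seven-membered lactolate, which leaves mono-adduct after work-up. The fallback sets out from 10 and avoids nucleophilic addition to the dialdehyde altogether. Pinnick oxidation (NaClO2, NaH2PO4, 2-methyl-2-butene, t-BuOH/H2O) gives 3,3',4',6-tetramethoxybiphenyl-2,2'-dicarboxylic acid F2. Oxalyl chloride with catalytic DMF in CH2Cl2 converts it into 3,3',4',6-tetramethoxybiphenyl-2,2'-dicarbonyl dichloride F3. Acyl Sonogashira coupling of F3 with 11 (PdCl2(PPh3)2 (cat.), CuI (cat.), Et3N, THF, rt) forms both ynones directly and comes back to the route at 14, replacing steps 5 and 6.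

Further compounds
F1 | step 4 | 2-[6-(2-iodo-3,6-dimethoxyphenyl)-2,3-dimethoxyphenyl]-1,3-dioxolane | COc1ccc(OC)c(I)c1-c1ccc(OC)c(OC)c1C1OCCO1
F2 | step 5 | 3,3',4',6-tetramethoxybiphenyl-2,2'-dicarboxylic acid | COc1ccc(OC)c(C(=O)O)c1-c1ccc(OC)c(OC)c1C(=O)O
F3 | step 5 | 3,3',4',6-tetramethoxybiphenyl-2,2'-dicarbonyl dichloride | COc1ccc(OC)c(C(Cl)=O)c1-c1ccc(OC)c(OC)c1C(Cl)=O
F4 | step 7 | 3-iodo-5-[3-iodo-8-methoxy-4-oxo-2-(2-phenylethyl)-4H-chromen-5-yl]-6-methoxy-2-(2-phenylethyl)-4H-chromen-4-one | O=c1c(I)c(CCc2ccccc2)oc2ccc(OC)c(-c3ccc(OC)c4oc(CCc5ccccc5)c(I)c(=O)c34)c12
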